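Ring B (C1, C5–C10; C1 = methyl-bearing fusion carbon, C6 = aroyloxy carbon, C8 = methyl-bearing alkene carbon, C10 = angeloyloxy carbon) is disconnected at C6–C7 and C8=C9, which excises C7–C8 with its methyl as propyne. The key step, a ruthenium-catalysed tandem enyne metathesis, stitches propyne between a C5 vinyl group and a C10 vinyl arm of a trans-disubstituted cyclopentane (ring A) and forms both bonds as the 6,8-diene. It exploits C6–C9 as a latent 1,3-diene and the trans fusion, which forbids direct diene ring closure. The precursor comes from an asymmetric Diels–Alder reaction, ozonolysis and proline aldol ring contraction; C6=C7 later becomes the 6α-carbinol.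

Key step: step 8

Remark on numbering: daucane numbering is used throughout (C2, C3 = ring A methylenes, C4 = isopropyl carbinol carbon, C5 = fusion CH, C7 = ring B methylene, C9 = alkene CH); β is the face of the C1 methyl group.

Assumption: the senses of induction in steps 2, 3 and 6 are taken from the accepted transition-state models of these catalysts, and the antipodal catalyst would be used if the opposite sense were found; angelic anhydride (7) and 4-acetoxybenzoyl chloride (18) are taken as purchasable.

Step 1
Reactants: 1 3-methylbut-1-yne; 2 ethene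
Product: 3 2-(propan-2-yl)buta-1,3-diene
Conditions: ethene (1 atm), second-generation Grubbs catalyst (3 mol%), CH2Cl2, rt
Reagents that add atoms: none
Why: Cross-enyne metathesis of a terminal alkyne with ethene, in which the ruthenium methylidene inserts the alkyne and should give the 2-substituted buta-1,3-diene with full atom economy.

Step 2
Reactants: 3 2-(propan-2-yl)buta-1,3-diene; 4 methacrolein
Product: 5 (1S)-1-methyl-4-(propan-2-yl)cyclohex-3-ene-1-carbaldehyde
Conditions: (S)-1-(2-methylphenyl)-3,3-diphenyltetrahydro-1H,3H-pyrrolo[1,2-c][1,3,2]oxazaborole activated with HN(SO2CF3)2 (10 mol%), CH2Cl2, −78 to −40 °C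
Reagents that add atoms: none
Why: Enantioselective Diels–Alder reaction in which the chiral cationic oxazaborolidine binds the s-trans enal and shields one face, while the 2-substituted diene adds with "para" regiochemistry, so that the quaternary C1 is set by the catalyst.

Step 3
Reactants: 5 (1S)-1-methyl-4-(propan-2-yl)cyclohex-3-ene-1-carbaldehyde
Product: 6 (1R)-1-[(1S)-1-methyl-4-(propan-2-yl)cyclohex-3-en-1-yl]prop-2-en-1-ol
Conditions: CH2=CHMgBr (2 equiv per zinc), ZnCl2, THF/toluene, 0 °C, then 1,4-dioxane and filtration from the magnesium halide; then (2R)-(+)-3-exo-morpholinoisoborneol (10 mol%), 5, −20 to 0 °C; H2O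
Reagents that add atoms: vinylmagnesium bromide C=C[Mg]Br; divinylzinc C=C[Zn]C=C
Why: Amino-alcohol-catalysed enantioselective alkenylzinc addition to an aldehyde (the divinylzinc being made in the flask by transmetallation of the Grignard reagent and freed of magnesium salts to suppress the racemic background reaction), in which the ligand and not the nearly symmetric ring environment of C1 decides the face, so that Re-face attack should give the (R)-carbinol at C10.

Step 4
Reactants: 6 (1R)-1-[(1S)-1-methyl-4-(propan-2-yl)cyclohex-3-en-1-yl]prop-2-en-1-ol; 7 angelic anhydride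
Product: 8 (1R)-1-[(1S)-1-methyl-4-(propan-2-yl)cyclohex-3-en-1-yl]prop-2-en-1-yl (2Z)-2-methylbut-2-enoate
Conditions: LiN(SiMe3)2, THF, −78 °C; then 7, −78 to 0 °C; H2O
Reagents that add atoms: none
Why: Acylation of the lithium alkoxide with the symmetrical anhydride needs no nucleophilic amine catalyst, so the hindered carbinol should be esterified with retention of the Z (angelate) geometry.

Step 5
Reactants: 8 (1R)-1-[(1S)-1-methyl-4-(propan-2-yl)cyclohex-3-en-1-yl]prop-2-en-1-yl (2Z)-2-methylbut-2-enoate
Product: 10 (3R,4S)-4,8-dimethyl-7-oxo-4-(2-oxoethyl)non-1-en-3-yl (2Z)-2-methylbut-2-enoate, via secondary ozonide 9 (not isolated)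
Conditions: O3 (1 equiv, Sudan Red 7B end point), CH2Cl2, −78 °C; then PPh3, −78 °C to rt
Reagents that add atoms: ozone O=[O+][O-]
Why: Criegee ozonolysis should take place at the electron-rich trisubstituted ring alkene, because the vinyl group is deactivated by the allylic ester and the angelate by conjugation, and reductive work-up then gives the keto aldehyde with C1 and C10 untouched.

Step 6
Reactants: 10 (3R,4S)-4,8-dimethyl-7-oxo-4-(2-oxoethyl)non-1-en-3-yl (2Z)-2-methylbut-2-enoate
Product: 11 (1R)-1-[(1S,2R,3R)-2-formyl-3-hydroxy-1-methyl-3-(propan-2-yl)cyclopentyl]prop-2-en-1-yl (2Z)-2-methylbut-2-enoate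
Conditions: D-proline (20 mol%), DMSO, rt
Reagents that add atoms: none
Why: Only the aldehyde can form an enamine with D-proline, and this attacks the ketone in a 5-enolexo aldol cyclisation through the hydrogen-bonded chair-like transition state (carboxylic acid on the ketone oxygen, isopropyl turned away from the iminium carbon), so that C5 is set by the catalyst with the formyl group trans to the bulky C10 side chain and the new C4 hydroxyl cis to the formyl group, an arrangement that also places the formyl group trans to both large neighbours and should therefore be the thermodynamic sink of this reversible aldol.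

Step 7
Reactants: 11 (1R)-1-[(1S,2R,3R)-2-formyl-3-hydroxy-1-methyl-3-(propan-2-yl)cyclopentyl]prop-2-en-1-yl (2Z)-2-methylbut-2-enoate
Product: 12 (1R)-1-[(1S,2R,3R)-2-ethenyl-3-hydroxy-1-methyl-3-(propan-2-yl)cyclopentyl]prop-2-en-1-yl (2Z)-2-methylbut-2-enoate
Conditions: Ph3PCH3Br, KN(SiMe3)2, THF, 0 °C; then 11, −78 to 0 °C
Reagents that add atoms: methyltriphenylphosphonium bromide C[P+](c1ccccc1)(c1ccccc1)c1ccccc1.[Br-]
Why: Wittig methylenation of the aldehyde, in which the non-stabilised ylide is too weak a base to deprotonate the tertiary alcohol (no retro-aldol cleavage) and leaves the ester alone, while any epimerisation at C5 would only favour the desired trans arrangement.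

Step 8
Reactants: 12 (1R)-1-[(1S,2R,3R)-2-ethenyl-3-hydroxy-1-methyl-3-(propan-2-yl)cyclopentyl]prop-2-en-1-yl (2Z)-2-methylbut-2-enoate; 13 propyne
Product: 14 10α-angeloyloxydauca-6,8-dien-4β-ol
Conditions: propyne (3 equiv), second-generation Hoveyda–Grubbs catalyst (10 mol%), toluene (0.01 M), 60 °C, sealed tube
Reagents that add atoms: none
Why: The ruthenium alkylidene should form first at the unhindered C5 vinyl group (Ru=C6) and add across propyne with C6 bonding to the unsubstituted alkyne carbon (new C6=C7 bond), giving through a ruthenacyclobutene the vinylcarbene Ru=C8(CH3), which closes onto the C10 vinyl group (new C8=C9 bond) and releases ethene. The closest known reaction type is the tandem intermolecular enyne metathesis–ring-closing metathesis that makes 1,3-cyclodienes from a terminal alkyne and a diene. Ring B is closed in the ring-closing metathesis event as a seven-membered ring through a metallacyclobutane, and both ring alkenes are necessarily cis. No stereocenter is created, and C1, C4, C5 and C10 are carried through unchanged because only sp2 carbons react. The step needs regioselectivity (the C5 vinyl group, not the C10 vinyl group, must engage propyne so that the methyl ends on C8), which the allylic ester and the adjacent quaternary C1 secure by retarding metathesis at the C10 vinyl group, and chemoselectivity against direct diene ring closure, which the strain of a trans-fused bicyclo[3.3.0]octene rules out. Open dienes with an E-configured C6=C7 bond cannot close and should re-enter the cycle by reversible metathesis.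

Step 9
Reactants: 14 10α-angeloyloxydauca-6,8-dien-4β-ol
Product: 15 10α-angeloyloxy-6β,7β-epoxydauc-8-en-4β-ol
Conditions: VO(acac)2 (5 mol%), tBuOOH, CH2Cl2, 0 °C
Reagents that add atoms: tert-butyl hydroperoxide CC(C)(C)OO
Why: Hydroxyl-directed vanadium-catalysed epoxidation, in which the homoallylic C4 hydroxyl should deliver the peroxide to the β face of the nearby C6=C7 bond and leave the remote C8=C9 bond and the electron-poor angelate alone, the epoxide configuration being lost in the next step.

Step 10
Reactants: 15 10α-angeloyloxy-6β,7β-epoxydauc-8-en-4β-ol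
Product: 16 10α-angeloyloxy-4β-hydroxydauc-8-en-6-one
Conditions: Pd(PPh3)4 (2 mol%), CH2Cl2, 0 °C to rt
Reagents that add atoms: none
Why: Isomerisation of a 1,3-diene monoepoxide to a β,γ-unsaturated ketone catalysed by zerovalent palladium, by opening to a π-allylpalladium alkoxide (C7–C9) and 1,2-hydride shift from C6 to C7, which should install the C6 carbonyl and the C7 methylene and leave the C8=C9 bond in place.

Step 11
Reactants: 16 10α-angeloyloxy-4β-hydroxydauc-8-en-6-one
Product: 17 10α-angeloyloxydauc-8-ene-4β,6α-diol
Conditions: Me4NBH(OAc)3, MeCN/AcOH, −30 °C; aqueous work-up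
Reagents that add atoms: none
Why: Evans–Saksena reduction, in which the C4 hydroxyl binds boron and delivers hydride intramolecularly to the β face of the C6 ketone through a six-membered chair transition state, should give the 1,3-anti (4β,6α) diol and leave the esters and the alkene untouched.

Step 12
Reactants: 17 10α-angeloyloxydauc-8-ene-4β,6α-diol; 18 4-acetoxybenzoyl chloride
Product: 19 6α-(4-acetoxybenzoyloxy)-10α-angeloyloxydauc-8-en-4β-ol
Conditions: Et3N, 4-(dimethylamino)pyridine (cat.), CH2Cl2, 0 °C to rt
Reagents that add atoms: none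
Why: Nucleophile-catalysed acylation should take place at the only secondary alcohol (C6), the tertiary C4 hydroxyl being too hindered to react.

Step 13
Reactants: 19 6α-(4-acetoxybenzoyloxy)-10α-angeloyloxydauc-8-en-4β-ol
Product: 20 10α-angeloyloxy-6α-(4-hydroxybenzoyloxy)dauc-8-en-4β-ol (target)
Conditions: pyrrolidine (1.2 equiv), CH2Cl2, 0 °C
Reagents that add atoms: none
Why: Chemoselective aminolysis of the phenolic acetate, which is far more electrophilic than the alkyl benzoate and the hindered angelate, should liberate the phenol.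

Compound list
1 | 3-methylbut-1-yne | CC(C)C#C | starting material
2 | ethene | C=C | starting material
3 | 2-(propan-2-yl)buta-1,3-diene | C=CC(=C)C(C)C | intermediate
4 | methacrolein (2-methylprop-2-enal) | CC(=C)C=O | starting material
5 | (1S)-1-methyl-4-(propan-2-yl)cyclohex-3-ene-1-carbaldehyde | O=C[C@@]1(C)CCC(C(C)C)=CC1 | intermediate
6 | (1R)-1-[(1S)-1-methyl-4-(propan-2-yl)cyclohex-3-en-1-yl]prop-2-en-1-ol | O[C@H](C=C)[C@@]1(C)CCC(C(C)C)=CC1 | intermediate
7 | angelic anhydride, (2Z)-2-methylbut-2-enoic anhydride | C/C=C(/C)C(=O)OC(=O)/C(C)=C\C | starting material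
8 | (1R)-1-[(1S)-1-methyl-4-(propan-2-yl)cyclohex-3-en-1-yl]prop-2-en-1-yl (2Z)-2-methylbut-2-enoate | C/C=C(/C)C(=O)O[C@H](C=C)[C@@]1(C)CCC(C(C)C)=CC1 | intermediate
9 | secondary ozonide of 8 (1,2,4-trioxolane across the former ring alkene; not isolated) | C/C=C(/C)C(=O)O[C@H](C=C)[C@@]1(C)CCC2(C(C)C)OOC(C1)O2 | intermediate
10 | (3R,4S)-4,8-dimethyl-7-oxo-4-(2-oxoethyl)non-1-en-3-yl (2Z)-2-methylbut-2-enoate | C/C=C(/C)C(=O)O[C@H](C=C)[C@@](C)(CCC(=O)C(C)C)CC=O | intermediate
11 | (1R)-1-[(1S,2R,3R)-2-formyl-3-hydroxy-1-methyl-3-(propan-2-yl)cyclopentyl]prop-2-en-1-yl (2Z)-2-methylbut-2-enoate | C/C=C(/C)C(=O)O[C@H](C=C)[C@@]1(C)CC[C@@](O)(C(C)C)[C@@H]1C=O | intermediate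
12 | (1R)-1-[(1S,2R,3R)-2-ethenyl-3-hydroxy-1-methyl-3-(propan-2-yl)cyclopentyl]prop-2-en-1-yl (2Z)-2-methylbut-2-enoate | C/C=C(/C)C(=O)O[C@H](C=C)[C@@]1(C)CC[C@@](O)(C(C)C)[C@@H]1C=C | intermediate
13 | propyne | CC#C | starting material
14 | 10α-angeloyloxydauca-6,8-dien-4β-ol (trans-fused, 1β-methyl, 5α-H) | C/C=C(/C)C(=O)O[C@@H]1C=C(C)C=C[C@@H]2[C@]1(C)CC[C@@]2(O)C(C)C | intermediate
15 | 10α-angeloyloxy-6β,7β-epoxydauc-8-en-4β-ol | C/C=C(/C)C(=O)O[C@@H]1C=C(C)[C@H]3O[C@H]3[C@@H]2[C@]1(C)CC[C@@]2(O)C(C)C | intermediate
16 | 10α-angeloyloxy-4β-hydroxydauc-8-en-6-one | C/C=C(/C)C(=O)O[C@@H]1C=C(C)CC(=O)[C@@H]2[C@]1(C)CC[C@@]2(O)C(C)C | intermediate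
17 | 10α-angeloyloxydauc-8-ene-4β,6α-diol | C/C=C(/C)C(=O)O[C@@H]1C=C(C)C[C@H](O)[C@@H]2[C@]1(C)CC[C@@]2(O)C(C)C | intermediate
18 | 4-acetoxybenzoyl chloride | CC(=O)Oc1ccc(cc1)C(Cl)=O | starting material
19 | 6α-(4-acetoxybenzoyloxy)-10α-angeloyloxydauc-8-en-4β-ol | C/C=C(/C)C(=O)O[C@@H]1C=C(C)C[C@H](OC(=O)c2ccc(OC(C)=O)cc2)[C@@H]2[C@]1(C)CC[C@@]2(O)C(C)C | intermediate
20 | 10α-angeloyloxy-6α-(4-hydroxybenzoyloxy)dauc-8-en-4β-ol | C/C=C(/C)C(=O)O[C@@H]1C=C(C)C[C@H](OC(=O)c2ccc(O)cc2)[C@@H]2[C@]1(C)CC[C@@]2(O)C(C)C | target

Total step count: 13. Longest linear sequence: 13 steps (from 3-methylbut-1-yne to 20).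

Steps most likely to fail

Step 8. The enyne event may take the wrong regiochemical course (propyne engaged by the C10 vinyl group, which would put the methyl on C7), open dienes with an E-configured C6=C7 bond may accumulate without closing, and propyne may oligomerise. The fallback sets out from 11 and gives up the single operation. Indium-mediated Barbier addition of 3-bromo-2-methylpropene in THF/H2O, chelation-controlled by the C4 hydroxyl, should give the 6α-configured homoallylic alcohol (1R)-1-{(1S,2S,3R)-3-hydroxy-2-[(1S)-1-hydroxy-3-methylbut-3-en-1-yl]-1-methyl-3-(propan-2-yl)cyclopentyl}prop-2-en-1-yl (2Z)-2-methylbut-2-enoate F1. Ring-closing metathesis of its 1,1-disubstituted alkene with the C10 vinyl group (second-generation Grubbs catalyst, CH2Cl2, 40 °C) then closes ring B, and the sequence comes back to the route at 17.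

Step 6. The tertiary aldol may dehydrate, closure onto the hindered isopropyl ketone may be slow, and facial control may be incomplete. The fallback sets out from 10. Piperidinium acetate in toluene at 80 °C should give, by aldol condensation, the enal (1R)-1-[(1S)-2-formyl-1-methyl-3-(propan-2-yl)cyclopent-2-en-1-yl]prop-2-en-1-yl (2Z)-2-methylbut-2-enoate F2. Weitz–Scheffer epoxidation (tBuOOH, DBU, CH2Cl2) anti to the C10 side chain should give the β-face 2,3-epoxide of this enal F3. SmI2 in THF/MeOH at −90 °C cleaves the Cα–O bond, and after equilibration of C5 with Et3N the route is rejoined at 11.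

Step 10. The allylic angelate may ionise, the π-allyl intermediate may be captured by oxygen, the enone may move into conjugation, and the trans fusion may be lost by enolisation toward C5. The fallback sets out from 15. Palladium-catalysed formate hydrogenolysis of the alkenyl oxirane (Pd2(dba)3, PBu3, HCO2H, Et3N, dioxane) delivers hydride to C7 and should give 10α-angeloyloxydauc-8-ene-4β,6β-diol F4. Dess–Martin oxidation of its secondary alcohol rejoins the route at 16.

Further compounds
F1 | step 8 | (1R)-1-{(1S,2S,3R)-3-hydroxy-2-[(1S)-1-hydroxy-3-methylbut-3-en-1-yl]-1-methyl-3-(propan-2-yl)cyclopentyl}prop-2-en-1-yl (2Z)-2-methylbut-2-enoate | C/C=C(/C)C(=O)O[C@H](C=C)[C@@]1(C)CC[C@@](O)(C(C)C)[C@@H]1[C@@H](O)CC(C)=C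
F2 | step 6 | (1R)-1-[(1S)-2-formyl-1-methyl-3-(propan-2-yl)cyclopent-2-en-1-yl]prop-2-en-1-yl (2Z)-2-methylbut-2-enoate | C/C=C(/C)C(=O)O[C@H](C=C)[C@@]1(C)CCC(C(C)C)=C1C=O
F3 | step 6 | β-face 2,3-epoxide of F2 (epoxy aldehyde) | C/C=C(/C)C(=O)O[C@H](C=C)[C@@]1(C)CC[C@]2(C(C)C)O[C@]12C=O
F4 | step 10 | 10α-angeloyloxydauc-8-ene-4β,6β-diol | C/C=C(/C)C(=O)O[C@@H]1C=C(C)C[C@@H](O)[C@@H]2[C@]1(C)CC[C@@]2(O)C(C)C
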